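**Plan**
- Retrosynthetic cuts: (i) the C6–O ester; (ii) C3–C4, which opens the cyclopentane to an isopropyl ketone on C5 and a 2-iodoethyl arm on C1; (iii) C8=C9 (ring-closing metathesis); (iv) C1–C5 ([3,3] shift of an allylic β-hydroxy ester); (v) the ester C–O bond, leaving two small fragments.
- Forward order: acyclic allylic ester → Claisen rearrangement (C1–C5) → seven-membered ring by metathesis → vinyl to iodoethyl, amide to isopropyl ketone → five-membered ring by samarium Barbier closure → desilylation and acylation.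
- Stereochemistry: C6 comes from ethyl (R)-4-chloro-3-hydroxybutanoate; C5 (anti to O6) and C1 (chair, E-alkene) are set together in the chelated dianion Claisen step; C4 is set in the ring closure under substrate control.
- Enabling feature: C4, the tertiary carbinol of the five-membered ring (OH, isopropyl), is bonded to the ring-fusion CH (C5) and reaches the quaternary C1 only through the unsubstituted C3H2–C2H2 bridge. A ketone on C5 and a primary iodide two carbons out from C1, held trans on the seven-membered ring, are therefore a 5-exo Barbier pair.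

Key step: step 12

Remark: daucane numbering is used (C1 quaternary methyl carbon, C2/C3 ring CH2, C4 carbinol, C5 ring-fusion CH, C6 ester carbon, C8=C9 ring alkene); the SMILES is read as (1R,4R,5S,6S), i.e. the 6-O-(4-methoxybenzoate) of jaeschkeanadiol, and all unnumbered reagents are taken as commercial.

Step 1
Reactants: 1 pent-1-en-4-yne
Product: 4 (2E)-3-methylhexa-2,5-dien-1-ol, via alkenyldimethylalane 2 (not isolated), via lithium alkenylaluminate 3 (not isolated)
Conditions: Me3Al (2 equiv), Cp2ZrCl2 (0.2 equiv), CH2Cl2, 0 °C to rt; n-BuLi, THF, −78 °C; (CH2O)n, −78 °C to rt; aq. work-up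
Reagents that add atoms: trimethylaluminium, C[Al](C)C; paraformaldehyde (as formaldehyde), C=O
Why: Zirconium-catalysed carboalumination adds methyl and aluminium syn across the terminal alkyne with aluminium on the terminal carbon (the isolated alkene is far slower), and the aluminate formed with n-BuLi is hydroxymethylated by formaldehyde with retention of alkene geometry, which should give the E allylic alcohol.

Step 2
Reactants: 5 ethyl (3R)-4-chloro-3-hydroxybutanoate
Product: 6 ethyl 2-[(2R)-oxiran-2-yl]acetate
Conditions: Ag2O (1.2 equiv), MeCN, 60 °C, dark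
Reagents that add atoms: none
Why: Silver-assisted intramolecular Williamson etherification closes the epoxide by attack of the hydroxyl oxygen on CH2Cl under non-basic conditions that spare the base-sensitive β,γ-epoxy ester, and no bond to the stereocentre is broken.

Step 3
Reactants: 6 ethyl 2-[(2R)-oxiran-2-yl]acetate
Product: 7 ethyl (3S)-3-hydroxy-5-methylhex-5-enoate
Conditions: isopropenylmagnesium bromide (1.5 equiv), CuI (10 mol %), THF, −40 °C; aq. NH4Cl
Reagents that add atoms: isopropenylmagnesium bromide, CC(=C)[Mg]Br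
Why: Copper-catalysed Grignard opening of a terminal epoxide takes place by SN2 attack at the CH2 carbon and is faster than addition to the ester at −40 °C, so the carbinol centre is retained (the change of descriptor from R to S is only one of priority).

Step 4
Reactants: 7 ethyl (3S)-3-hydroxy-5-methylhex-5-enoate, 4 (2E)-3-methylhexa-2,5-dien-1-ol
Product: 8 (2E)-3-methylhexa-2,5-dien-1-yl (3S)-3-hydroxy-5-methylhex-5-enoate
Conditions: Ti(OEt)4 (10 mol %), 4 (1.5 equiv), toluene, 100 °C, EtOH distilled out
Reagents that add atoms: none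
Why: Titanate-catalysed transesterification is an equilibrium driven by removal of ethanol and runs under neutral conditions that leave the free β-hydroxyl group, the skipped diene and the stereocentre untouched.

Step 5
Reactants: 8 (2E)-3-methylhexa-2,5-dien-1-yl (3S)-3-hydroxy-5-methylhex-5-enoate
Product: 10 (2S,3S)-3-hydroxy-5-methyl-2-[(3S)-3-methylhexa-1,5-dien-3-yl]hex-5-enoic acid, via dilithium enolate alkoxide 9 (not isolated)
Conditions: LDA (2.2 equiv), THF, −78 °C; then warm to 50 °C; 1 M HCl
Reagents that add atoms: none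
Why: Ester-enolate Claisen ([3,3]) rearrangement of the lithium-chelated β-oxido enolate (Ireland–Claisen type, dianion variant): the chelate fixes the enolate geometry with C6 cis to O–Li and shields one face as in a Fráter–Seebach alkylation, so the new bond forms anti to the C6 oxygen (C5 = S), and the chair transition state with the E-alkene (allyl equatorial, methyl axial) transmits this to the quaternary centre C1.

Step 6
Reactants: 10 (2S,3S)-3-hydroxy-5-methyl-2-[(3S)-3-methylhexa-1,5-dien-3-yl]hex-5-enoic acid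
Product: 11 (2S,3S)-3-hydroxy-N-methoxy-N,5-dimethyl-2-[(3S)-3-methylhexa-1,5-dien-3-yl]hex-5-enamide
Conditions: MeNH(OMe)·HCl, EDC·HCl, HOBt, i-Pr2NEt, CH2Cl2, 0 °C to rt
Reagents that add atoms: N,O-dimethylhydroxylamine hydrochloride, CNOC.Cl
Why: Carbodiimide/HOBt coupling forms the N-methoxy-N-methylamide through the benzotriazolyl active ester under nearly neutral conditions, so the α-stereocentre should not epimerise and the hindered secondary hydroxyl should not compete with the amine.

Step 7
Reactants: 11 (2S,3S)-3-hydroxy-N-methoxy-N,5-dimethyl-2-[(3S)-3-methylhexa-1,5-dien-3-yl]hex-5-enamide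
Product: 12 (2S,3S)-3-[(tert-butyldimethylsilyl)oxy]-N-methoxy-N,5-dimethyl-2-[(3S)-3-methylhexa-1,5-dien-3-yl]hex-5-enamide
Conditions: TBSOTf, 2,6-lutidine, CH2Cl2, −78 to 0 °C
Reagents that add atoms: tert-butyldimethylsilyl triflate, CC(C)(C)[Si](C)(C)OS(=O)(=O)C(F)(F)F
Why: Silylation with the silyl triflate and a hindered pyridine base is the standard method for congested secondary alcohols and caps the oxygen at C6 against retro-aldol cleavage, elimination and proton transfer in the later organometallic steps.

Step 8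
Reactants: 12 (2S,3S)-3-[(tert-butyldimethylsilyl)oxy]-N-methoxy-N,5-dimethyl-2-[(3S)-3-methylhexa-1,5-dien-3-yl]hex-5-enamide
Product: 13 (1S,2S,7S)-7-[(tert-butyldimethylsilyl)oxy]-2-ethenyl-N-methoxy-N,2,5-trimethylcyclohept-4-ene-1-carboxamide
Conditions: second-generation Grubbs catalyst RuCl2(=CHPh)(PCy3)(H2IMes) (5 mol %), CH2Cl2 (5 mM), 40 °C
Reagents that add atoms: none
Why: Ring-closing olefin metathesis: the ruthenium carbene loads on the unhindered allyl group and closes onto the 1,1-disubstituted alkene to give the trisubstituted cycloheptene with loss of ethylene, while the vinyl group on the quaternary carbon is too hindered to initiate and could only give a four-membered ring with the allyl-derived carbene.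

Step 9
Reactants: 13 (1S,2S,7S)-7-[(tert-butyldimethylsilyl)oxy]-2-ethenyl-N-methoxy-N,2,5-trimethylcyclohept-4-ene-1-carboxamide
Product: 15 (1S,2S,7S)-7-[(tert-butyldimethylsilyl)oxy]-2-(2-hydroxyethyl)-N-methoxy-N,2,5-trimethylcyclohept-4-ene-1-carboxamide, via B-alkyl-9-borabicyclononane 14 (not isolated)
Conditions: 9-BBN (1.5 equiv), THF, rt; then NaOH, H2O2, 0 °C to rt
Reagents that add atoms: hydrogen peroxide, OO
Why: Hydroboration–oxidation with the bulky dialkylborane 9-BBN is anti-Markovnikov and selective for the monosubstituted vinyl group over the trisubstituted ring alkene, and the amide and silyl ether do not react at room temperature.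

Step 10
Reactants: 15 (1S,2S,7S)-7-[(tert-butyldimethylsilyl)oxy]-2-(2-hydroxyethyl)-N-methoxy-N,2,5-trimethylcyclohept-4-ene-1-carboxamide
Product: 16 1-[(1S,2S,7S)-7-[(tert-butyldimethylsilyl)oxy]-2-(2-hydroxyethyl)-2,5-dimethylcyclohept-4-en-1-yl]-2-methylpropan-1-one
Conditions: i-PrLi (3.2 equiv), THF, −78 to −20 °C; aq. NH4Cl
Reagents that add atoms: isopropyllithium, [Li]C(C)C
Why: Weinreb ketone synthesis: after deprotonation of the hydroxyl group the organolithium adds once to the N-methoxy-N-methylamide to give a lithium-chelated tetrahedral intermediate that collapses to the ketone only on aqueous work-up, so over-addition is excluded.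

Step 11
Reactants: 16 1-[(1S,2S,7S)-7-[(tert-butyldimethylsilyl)oxy]-2-(2-hydroxyethyl)-2,5-dimethylcyclohept-4-en-1-yl]-2-methylpropan-1-one
Product: 17 1-[(1S,2S,7S)-7-[(tert-butyldimethylsilyl)oxy]-2-(2-iodoethyl)-2,5-dimethylcyclohept-4-en-1-yl]-2-methylpropan-1-one
Conditions: PPh3, I2, imidazole, CH2Cl2, 0 °C
Reagents that add atoms: iodine, II
Why: Appel iodination turns the primary alcohol into its alkoxyphosphonium ion, which iodide displaces by SN2; the ketone, silyl ether and ring alkene are inert, and any lactol form of the δ-hydroxy ketone drains through the open chain.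

Step 12
Reactants: 17 1-[(1S,2S,7S)-7-[(tert-butyldimethylsilyl)oxy]-2-(2-iodoethyl)-2,5-dimethylcyclohept-4-en-1-yl]-2-methylpropan-1-one
Product: 19 (3R,3aS,4S,8aR)-4-[(tert-butyldimethylsilyl)oxy]-6,8a-dimethyl-3-(propan-2-yl)-1,2,3,3a,4,5,8,8a-octahydroazulen-3-ol, via alkylsamarium diiodide 18 (not isolated)
Conditions: SmI2 (2.5 equiv, 0.1 M in THF), HMPA (10 equiv), THF (0.01 M), −78 to 0 °C; aq. NH4Cl
Reagents that add atoms: none
Why: Samarium diiodide/HMPA reduces the primary C–I bond in two single-electron steps (alkyl radical, then alkylsamarium 18), and the carbon–samarium bond adds to the isopropyl ketone five atoms away, the alkoxide being protonated on work-up. The closest known reaction type is the intramolecular samarium Barbier cyclisation of ω-iodoalkyl ketones to bicyclic tertiary cyclopentanols. The five-membered ring closes in the 5-exo-trig mode onto the carbonyl carbon and becomes trans-fused to the cycloheptene, because the isobutyryl group on C5 and the two-carbon arm on C1 are trans and can both lie pseudo-equatorial. The one new stereocentre, C4, is set by the substrate: in the closing transition state the carbonyl plane is perpendicular to the forming ring, so the isopropyl group takes the side of the small C5–H and stays clear of the C5–C6 bond, the bulky silyloxy group and the angular methyl, which puts the oxygen cis to C6 and to the C1 methyl group as in the target. The step needs C–I reduction to outrun ketyl formation, elimination and simple protonation; the fast iodide reduction by the HMPA complex at −78 °C, the aprotic medium and the capped, non-acidic C6 oxygen should secure this.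

Step 13
Reactants: 19 (3R,3aS,4S,8aR)-4-[(tert-butyldimethylsilyl)oxy]-6,8a-dimethyl-3-(propan-2-yl)-1,2,3,3a,4,5,8,8a-octahydroazulen-3-ol
Product: 20 jaeschkeanadiol, (3R,3aS,4S,8aR)-6,8a-dimethyl-3-(propan-2-yl)-1,2,3,3a,4,5,8,8a-octahydroazulene-3,4-diol
Conditions: TBAF, THF, rt to 50 °C
Reagents that add atoms: none
Why: Fluoride cleaves the silicon–oxygen bond (strong Si–F bond) and frees the secondary alcohol; the tertiary alcohol and the alkene are not affected.

Step 14
Reactants: 20 jaeschkeanadiol
Product: 21 fertidin, (3R,3aS,4S,8aR)-3-hydroxy-6,8a-dimethyl-3-(propan-2-yl)-1,2,3,3a,4,5,8,8a-octahydroazulen-4-yl 4-methoxybenzoate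
Conditions: 4-MeOC6H4COCl (1.5 equiv), Et3N, DMAP (0.2 equiv), CH2Cl2, 0 °C to rt
Reagents that add atoms: 4-methoxybenzoyl chloride, COc1ccc(C(Cl)=O)cc1
Why: DMAP-catalysed acylation through the acylpyridinium ion differentiates the secondary from the tertiary hydroxyl group on steric grounds, so only O6 should be esterified.

**Compound list**
1 | pent-1-en-4-yne | C=CCC#C | starting material
2 | (E)-dimethyl(2-methylpenta-1,4-dien-1-yl)alane | C=CC/C(C)=C/[Al](C)C | intermediate
3 | lithium butyl(dimethyl)[(E)-2-methylpenta-1,4-dien-1-yl]aluminate | [Li+].C=CC/C(C)=C/[Al-](C)(C)CCCC | intermediate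
4 | (2E)-3-methylhexa-2,5-dien-1-ol | C=CC/C(C)=C/CO | intermediate
5 | ethyl (3R)-4-chloro-3-hydroxybutanoate | CCOC(=O)C[C@@H](O)CCl | starting material
6 | ethyl 2-[(2R)-oxiran-2-yl]acetate | CCOC(=O)C[C@@H]1CO1 | intermediate
7 | ethyl (3S)-3-hydroxy-5-methylhex-5-enoate | CCOC(=O)C[C@@H](O)CC(C)=C | intermediate
8 | (2E)-3-methylhexa-2,5-dien-1-yl (3S)-3-hydroxy-5-methylhex-5-enoate | C=CC/C(C)=C/COC(=O)C[C@@H](O)CC(C)=C | intermediate
9 | dilithium enolate alkoxide of 8 (C6 cis to O–Li, chelated) | C=CC/C(C)=C/CO/C(O[Li])=C/[C@@H](O[Li])CC(C)=C | intermediate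
10 | (2S,3S)-3-hydroxy-5-methyl-2-[(3S)-3-methylhexa-1,5-dien-3-yl]hex-5-enoic acid | OC(=O)[C@@H]([C@](C)(C=C)CC=C)[C@@H](O)CC(C)=C | intermediate
11 | (2S,3S)-3-hydroxy-N-methoxy-N,5-dimethyl-2-[(3S)-3-methylhexa-1,5-dien-3-yl]hex-5-enamide | CON(C)C(=O)[C@@H]([C@](C)(C=C)CC=C)[C@@H](O)CC(C)=C | intermediate
12 | (2S,3S)-3-[(tert-butyldimethylsilyl)oxy]-N-methoxy-N,5-dimethyl-2-[(3S)-3-methylhexa-1,5-dien-3-yl]hex-5-enamide | CON(C)C(=O)[C@@H]([C@](C)(C=C)CC=C)[C@@H](O[Si](C)(C)C(C)(C)C)CC(C)=C | intermediate
13 | (1S,2S,7S)-7-[(tert-butyldimethylsilyl)oxy]-2-ethenyl-N-methoxy-N,2,5-trimethylcyclohept-4-ene-1-carboxamide | CON(C)C(=O)[C@@H]1[C@@H](O[Si](C)(C)C(C)(C)C)CC(C)=CC[C@@]1(C)C=C | intermediate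
14 | B-alkyl-9-borabicyclo[3.3.1]nonane from 13 (boron on the terminal carbon of the former vinyl group) | CON(C)C(=O)[C@@H]1[C@@H](O[Si](C)(C)C(C)(C)C)CC(C)=CC[C@@]1(C)CCB1C2CCCC1CCC2 | intermediate
15 | (1S,2S,7S)-7-[(tert-butyldimethylsilyl)oxy]-2-(2-hydroxyethyl)-N-methoxy-N,2,5-trimethylcyclohept-4-ene-1-carboxamide | CON(C)C(=O)[C@@H]1[C@@H](O[Si](C)(C)C(C)(C)C)CC(C)=CC[C@@]1(C)CCO | intermediate
16 | 1-[(1S,2S,7S)-7-[(tert-butyldimethylsilyl)oxy]-2-(2-hydroxyethyl)-2,5-dimethylcyclohept-4-en-1-yl]-2-methylpropan-1-one | CC(C)C(=O)[C@@H]1[C@@H](O[Si](C)(C)C(C)(C)C)CC(C)=CC[C@@]1(C)CCO | intermediate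
17 | 1-[(1S,2S,7S)-7-[(tert-butyldimethylsilyl)oxy]-2-(2-iodoethyl)-2,5-dimethylcyclohept-4-en-1-yl]-2-methylpropan-1-one | CC(C)C(=O)[C@@H]1[C@@H](O[Si](C)(C)C(C)(C)C)CC(C)=CC[C@@]1(C)CCI | intermediate
18 | alkylsamarium diiodide from 17 (SmI2 group in place of iodine) | CC(C)C(=O)[C@@H]1[C@@H](O[Si](C)(C)C(C)(C)C)CC(C)=CC[C@@]1(C)CC[Sm](I)I | intermediate
19 | (3R,3aS,4S,8aR)-4-[(tert-butyldimethylsilyl)oxy]-6,8a-dimethyl-3-(propan-2-yl)-1,2,3,3a,4,5,8,8a-octahydroazulen-3-ol | CC(C)(C)[Si](C)(C)O[C@H]1CC(C)=CC[C@@]2(C)CC[C@@](O)(C(C)C)[C@H]12 | intermediate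
20 | jaeschkeanadiol, (3R,3aS,4S,8aR)-6,8a-dimethyl-3-(propan-2-yl)-1,2,3,3a,4,5,8,8a-octahydroazulene-3,4-diol | O[C@H]1CC(C)=CC[C@@]2(C)CC[C@@](O)(C(C)C)[C@H]12 | intermediate
21 | fertidin, (3R,3aS,4S,8aR)-3-hydroxy-6,8a-dimethyl-3-(propan-2-yl)-1,2,3,3a,4,5,8,8a-octahydroazulen-4-yl 4-methoxybenzoate | COc1ccc(C(=O)O[C@H]2CC(C)=CC[C@@]3(C)CC[C@@](O)(C(C)C)[C@H]23)cc1 | target

**Step count and risks**
Total step count: 14. Longest linear sequence: 13 steps (5 to 21, steps 2–14); step 1 supplies alcohol 4 in a side branch.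

Steps most likely to fail:

Step 12. The alkylsamarium may be protonated before it reaches the carbonyl group (loss of iodine without ring closure), the ketone may be reduced through its ketyl, or attack on the other carbonyl face may give the C4 epimer. The fallback sets out from 13 and closes the same C3–C4 bond by a different event. The N-methoxy-N-methylamide is reduced with diisobutylaluminium hydride (THF, −78 °C) to (1S,2S,7S)-7-[(tert-butyldimethylsilyl)oxy]-2-ethenyl-2,5-dimethylcyclohept-4-ene-1-carbaldehyde F1. The cationic rhodium–diphosphine catalyst [Rh(dppe)]ClO4 (CH2Cl2, rt) should then add the formyl C–H bond across the vinyl group (intramolecular hydroacylation of a 4-pentenal) to give the trans-fused ketone (3aS,4S,8aR)-4-[(tert-butyldimethylsilyl)oxy]-6,8a-dimethyl-2,3a,4,5,8,8a-hexahydroazulen-3(1H)-one F2. Isopropylmagnesium chloride with CeCl3 (THF, −78 °C) should add from the face opposite the angular methyl group, which would have to be verified, and returns the route at 19.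

Step 5. The lithium enolate may fragment to a ketene and the allylic alkoxide before the hindered [3,3] shift, excess base may isomerise the skipped diene, or face and chair/boat selectivity may erode. The fallback sets out from 8. The C6 hydroxyl is silylated first (TBSOTf, 2,6-lutidine) to give (2E)-3-methylhexa-2,5-dien-1-yl (3S)-3-[(tert-butyldimethylsilyl)oxy]-5-methylhex-5-enoate F3. This is enolised with LDA in THF–HMPA and trapped with Me3SiCl at −78 °C as the (Z)-trimethylsilyl ketene acetal F4 (C6 cis to OSi, the geometry of the chelate). The neutral ketene acetal rearranges on warming (Ireland–Claisen rearrangement proper), with face selection now resting on the silyloxy stereocentre, and hydrolysis of the silyl ester gives (2S,3S)-3-[(tert-butyldimethylsilyl)oxy]-5-methyl-2-[(3S)-3-methylhexa-1,5-dien-3-yl]hex-5-enoic acid F5. Amide coupling as in step 6 returns the route at 12.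

Step 10. Congestion around the amide may lead to deprotonation at C5 (loss of configuration) or to no addition. The fallback sets out from 15. Isopropenylmagnesium bromide, a smaller sp2 nucleophile that cannot transfer a β-hydride, is added (THF, 0 °C) to give the enone 1-[(1S,2S,7S)-7-[(tert-butyldimethylsilyl)oxy]-2-(2-hydroxyethyl)-2,5-dimethylcyclohept-4-en-1-yl]-2-methylprop-2-en-1-one F6. Its conjugated C=C bond is then reduced by 1,4-hydride delivery with [(Ph3P)CuH]6 (benzene, rt), which returns the route at 16.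

Further compounds
F1 | step 12 | (1S,2S,7S)-7-[(tert-butyldimethylsilyl)oxy]-2-ethenyl-2,5-dimethylcyclohept-4-ene-1-carbaldehyde | O=C[C@@H]1[C@@H](O[Si](C)(C)C(C)(C)C)CC(C)=CC[C@@]1(C)C=C
F2 | step 12 | (3aS,4S,8aR)-4-[(tert-butyldimethylsilyl)oxy]-6,8a-dimethyl-2,3a,4,5,8,8a-hexahydroazulen-3(1H)-one | CC(C)(C)[Si](C)(C)O[C@H]1CC(C)=CC[C@@]2(C)CCC(=O)[C@H]12
F3 | step 5 | (2E)-3-methylhexa-2,5-dien-1-yl (3S)-3-[(tert-butyldimethylsilyl)oxy]-5-methylhex-5-enoate | C=CC/C(C)=C/COC(=O)C[C@@H](O[Si](C)(C)C(C)(C)C)CC(C)=C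
F4 | step 5 | (Z)-trimethylsilyl ketene acetal of F3 | C=CC/C(C)=C/CO/C(O[Si](C)(C)C)=C/[C@@H](O[Si](C)(C)C(C)(C)C)CC(C)=C
F5 | step 5 | (2S,3S)-3-[(tert-butyldimethylsilyl)oxy]-5-methyl-2-[(3S)-3-methylhexa-1,5-dien-3-yl]hex-5-enoic acid | OC(=O)[C@@H]([C@](C)(C=C)CC=C)[C@@H](O[Si](C)(C)C(C)(C)C)CC(C)=C
F6 | step 10 | 1-[(1S,2S,7S)-7-[(tert-butyldimethylsilyl)oxy]-2-(2-hydroxyethyl)-2,5-dimethylcyclohept-4-en-1-yl]-2-methylprop-2-en-1-one | CC(=C)C(=O)[C@@H]1[C@@H](O[Si](C)(C)C(C)(C)C)CC(C)=CC[C@@]1(C)CCO
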